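Ring B (C5–C6–C7–C8–C9–C10) is treated as the cyclohexene of an intramolecular Diels–Alder reaction. The C7 oxygen, flanked by C6H2 and the C8 methylene, marks a 2-silyloxydiene (C5=C6–C7(OSi)=C8); C9 and C10 come from an (E)-trisubstituted enoate whose carbonyl is C11. One thermal cycloaddition of an acyclic triene closes rings A and B, forms C5–C10 and C8–C9, and sets C5, C9 and the quaternary C10 under control of the single C4 stereocentre. That centre (C4 with its methyl and the C19 ester) is taken from (S)-malic ester by two Fráter–Seebach alkylations. The side chain and the C7/C8 functions are added afterwards.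

Key step: step 9

Assumption: labdane numbering (C1–C20) is used for the bicyclic compounds (5α-H, 9α-H, 10β-CH3; C19 is the axial 4β-carboxyl carbon, C18 the 4α-methyl), and the target is read as the 4S,5R,7S,9R,10R enantiomer with a 7β-acetoxy group.

Step 1
Reactants: 1 dimethyl (S)-malate; 2 allyl bromide
Product: 3 dimethyl (2S,3R)-2-hydroxy-3-(prop-2-en-1-yl)butanedioate
Conditions: LDA (2.2 equiv), THF, −78 → −20 °C; then 2, −78 → −10 °C; aq. NH4Cl
Reagents that add atoms: allyl bromide (2), C=CCBr
Why: Fráter–Seebach alkylation, in which the chelated lithium alkoxide–enolate dianion is attacked on the face anti to the C2 substituent, which should give the 2S,3R (anti) product.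

Step 2
Reactants: 3 dimethyl (2S,3R)-2-hydroxy-3-(prop-2-en-1-yl)butanedioate; 4 iodomethane
Product: 5 dimethyl (2S,3S)-2-hydroxy-3-methyl-3-(prop-2-en-1-yl)butanedioate
Conditions: LDA (2.3 equiv), THF/DMPU, −78 → −20 °C; then MeI, −78 → 0 °C
Reagents that add atoms: iodomethane (4), CI
Why: second Fráter–Seebach alkylation, in which the tetrasubstituted chelated enolate is again attacked on the face anti to the C2 substituent, so methyl enters where allyl entered in step 1 and the quaternary centre (the future C4 with C18 and C19) should form as 3S.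

Step 3
Reactants: 6 methyl acetoacetate; 7 trifluoromethanesulfonic anhydride
Product: 8 methyl (2E)-3-(trifluoromethanesulfonyloxy)but-2-enoate
Conditions: Tf2O (1.2 equiv), aq. Me4NOH, toluene, 5 °C
Reagents that add atoms: trifluoromethanesulfonic anhydride (7), O=S(=O)(OS(=O)(=O)C(F)(F)F)C(F)(F)F
Why: O-sulfonylation of the β-keto ester enolate, where the non-chelating tetramethylammonium counter-ion favours the enolate with oxygen anti to the ester and should give the E-enol triflate.

Step 4
Reactants: 5 dimethyl (2S,3S)-2-hydroxy-3-methyl-3-(prop-2-en-1-yl)butanedioate; 8 methyl (2E)-3-(trifluoromethanesulfonyloxy)but-2-enoate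
Product: 10 dimethyl (2S,3S)-2-hydroxy-3-[(4E)-6-methoxy-4-methyl-6-oxohex-4-en-1-yl]-3-methylbutanedioate, via B-alkyl-9-BBN 9 (not isolated)
Conditions: 9-BBN (2.5 equiv), THF, 0 °C → rt; then 8, Pd(dppf)Cl2 (5 mol %), aq. K3PO4, DMF, rt
Reagents that add atoms: enol triflate (8), COC(=O)/C=C(\C)OS(=O)(=O)C(F)(F)F
Why: anti-Markovnikov hydroboration of the terminal alkene followed by B-alkyl Suzuki–Miyaura coupling, which retains the enol triflate geometry and should give the E-enoate (the future C9=C10 dienophile carrying C20).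

Step 5
Reactants: 10 dimethyl (2S,3S)-2-hydroxy-3-[(4E)-6-methoxy-4-methyl-6-oxohex-4-en-1-yl]-3-methylbutanedioate
Product: 11 (2S,3S,7E)-2-hydroxy-9-methoxy-3-(methoxycarbonyl)-3,7-dimethyl-9-oxonon-7-enoic acid
Conditions: LiOH (1.05 equiv), THF/H2O, 0 °C; then 1 M HCl
Reagents that add atoms: lithium hydroxide, [Li+].[OH-]
Why: chemoselective saponification, since the α-hydroxy ester is the most electrophilic and least hindered ester while the ester on the quaternary carbon and the β,β-disubstituted enoate react much more slowly.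

Step 6
Reactants: 11 (2S,3S,7E)-2-hydroxy-9-methoxy-3-(methoxycarbonyl)-3,7-dimethyl-9-oxonon-7-enoic acid
Product: 12 dimethyl (2E,7S)-7-formyl-3,7-dimethyloct-2-enedioate
Conditions: Pb(OAc)4 (1.1 equiv), benzene, rt
Reagents that add atoms: none
Why: oxidative decarboxylation of an α-hydroxy acid with lead tetraacetate (glycol-type cleavage) gives the aldehyde (the future C5), and the adjacent quaternary centre cannot epimerise.

Step 7
Reactants: 12 dimethyl (2E,7S)-7-formyl-3,7-dimethyloct-2-enedioate; 13 1-(triphenylphosphoranylidene)propan-2-one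
Product: 14 dimethyl (2E,7S)-3,7-dimethyl-7-[(1E)-3-oxobut-1-en-1-yl]oct-2-enedioate
Conditions: toluene, 100 °C
Reagents that add atoms: 1-(triphenylphosphoranylidene)propan-2-one (13), CC(=O)C=P(c1ccccc1)(c1ccccc1)c1ccccc1
Why: Wittig olefination of a non-enolisable aldehyde with a stabilised ylide, which should give the E-enone (C5=C6–C7=O with C8 as the methyl).

Step 8
Reactants: 14 dimethyl (2E,7S)-3,7-dimethyl-7-[(1E)-3-oxobut-1-en-1-yl]oct-2-enedioate; 15 tert-butyldimethylsilyl trifluoromethanesulfonate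
Product: 16 dimethyl (2E,7S)-7-[(1E)-3-(tert-butyldimethylsilyloxy)buta-1,3-dien-1-yl]-3,7-dimethyloct-2-enedioate
Conditions: TBSOTf (1.3 equiv), Et3N (2 equiv), CH2Cl2, −78 → 0 °C
Reagents that add atoms: tert-butyldimethylsilyl trifluoromethanesulfonate (15), CC(C)(C)[Si](C)(C)OS(=O)(=O)C(F)(F)F
Why: soft enolisation of the methyl ketone, the only enolisable position, gives the cross-conjugated 2-silyloxydiene while the esters are not silylated.

Step 9
Reactants: 16 dimethyl (2E,7S)-7-[(1E)-3-(tert-butyldimethylsilyloxy)buta-1,3-dien-1-yl]-3,7-dimethyloct-2-enedioate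
Product: 17 dimethyl (1S,4aS,5S,8aR)-7-(tert-butyldimethylsilyloxy)-1,4a-dimethyl-1,2,3,4,4a,5,6,8a-octahydronaphthalene-1,5-dicarboxylate
Conditions: toluene (0.01 M), BHT (cat.), 160 °C, sealed tube
Reagents that add atoms: none
Why: Concerted, asynchronous thermal [4+2] cycloaddition (type 1 intramolecular Diels–Alder reaction of a 2-silyloxy-1,3,9-decatriene with a terminally ester-activated dienophile) that forms C5–C10 and C8–C9 together. Ring B closes as the cyclohexene of the cycloaddition, suprafacial on both partners, and ring A closes through the three-methylene tether in a chair-like arrangement with the tether exo. The E-geometry of the enoate fixes C20 cis to C11, and the ester-endo transition state (secondary orbital overlap with the diene) should give the trans ring fusion with 5α-H, 10β-CH3 and 9β-CO2Me. Facial selectivity comes from C4: the chair places the C19 ester axial and the C18 methyl equatorial, which avoids a methyl/methyl syn-pentane contact with C20, so the dienophile should add to the diene face that puts 4β-CO2Me cis to C20. The tether enforces the regiochemistry against the electronic preference of the 2-silyloxy group, so heat is needed; the selectivities required are endo over exo and the diene face, secured by the ester and by the quaternary C4.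

Step 10
Reactants: 17 dimethyl (1S,4aS,5S,8aR)-7-(tert-butyldimethylsilyloxy)-1,4a-dimethyl-1,2,3,4,4a,5,6,8a-octahydronaphthalene-1,5-dicarboxylate; 18 methyltriphenylphosphonium bromide
Product: 20 methyl (1S,4aR,5R,8aR)-7-(tert-butyldimethylsilyloxy)-5-ethenyl-1,4a-dimethyl-1,2,3,4,4a,5,6,8a-octahydronaphthalene-1-carboxylate, via aldehyde 19 (not isolated)
Conditions: DIBAL-H (1.1 equiv), toluene, −78 °C; then Ph3P=CH2 (from 18, KHMDS, THF), −78 °C → rt
Reagents that add atoms: methyltriphenylphosphonium bromide (18), C[P+](c1ccccc1)(c1ccccc1)c1ccccc1.[Br-]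
Why: DIBAL-H half-reduction of the secondary C11 ester (the axial C19 ester on the quaternary carbon, syn to C20, is far more hindered) and in situ Wittig methylenation of the released aldehyde, with the equatorial C9 substituent being the stable epimer.

Step 11
Reactants: 8 methyl (2E)-3-(trifluoromethanesulfonyloxy)but-2-enoate
Product: 21 (2E)-4-hydroxybut-2-en-2-yl trifluoromethanesulfonate
Conditions: DIBAL-H (2.2 equiv), CH2Cl2, −78 °C
Reagents that add atoms: none
Why: 1,2-reduction of the enoate to the allylic alcohol, with the enol triflate inert to DIBAL-H at low temperature and its E-geometry retained.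

Step 12
Reactants: 20 methyl (1S,4aR,5R,8aR)-7-(tert-butyldimethylsilyloxy)-5-ethenyl-1,4a-dimethyl-1,2,3,4,4a,5,6,8a-octahydronaphthalene-1-carboxylate; 21 (2E)-4-hydroxybut-2-en-2-yl trifluoromethanesulfonate
Product: 23 methyl 7-(tert-butyldimethylsilyloxy)-15-hydroxy-17-norlabda-6,13E-dien-19-oate, via B-alkyl-9-BBN 22 (not isolated)
Conditions: 9-BBN (1.5 equiv), THF, rt; then 21, Pd(dppf)Cl2 (5 mol %), aq. K3PO4, DMF, rt → 40 °C
Reagents that add atoms: hydroxy enol triflate (21), OC/C=C(\C)OS(=O)(=O)C(F)(F)F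
Why: 9-BBN hydroborates the monosubstituted vinyl group and not the trisubstituted silyl enol ether, and B-alkyl Suzuki–Miyaura coupling with retention gives the 13E trisubstituted alkene and completes the side chain.

Step 13
Reactants: 23 methyl 7-(tert-butyldimethylsilyloxy)-15-hydroxy-17-norlabda-6,13E-dien-19-oate
Product: 24 methyl 15-hydroxy-7-oxo-17-norlabd-13E-en-19-oate
Conditions: TBAF (1.1 equiv), AcOH (1.1 equiv), THF, 0 °C
Reagents that add atoms: none
Why: fluoride cleavage of the silyl enol ether with buffered protonation of the enolate unmasks the C7 ketone, and no epimerisable stereocentre is adjacent.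

Step 14
Reactants: 24 methyl 15-hydroxy-7-oxo-17-norlabd-13E-en-19-oate; 25 N,N-dimethylmethyleneiminium iodide (Eschenmoser's salt)
Product: 28 methyl 15-hydroxy-7-oxolabda-8(17),13E-dien-19-oate, via Mannich base 26 (not isolated), via ammonium iodide 27 (not isolated)
Conditions: LiHMDS (2.3 equiv), THF, −78 °C; 25, −78 °C → rt; then MeI, CH2Cl2, rt; then aq. NaHCO3
Reagents that add atoms: N,N-dimethylmethyleneiminium iodide (25), C=[N+](C)C.[I-]
Why: kinetic enolisation toward C8 (the axial C6 hydrogen is shielded by the axial C19 ester and C20, and the C7=C8 enolate corresponds to the favoured 2-ene enolate of trans-fused 3-ketones), then Mannich reaction with Eschenmoser's salt, N-methylation and base-induced elimination of trimethylamine give the exocyclic enone.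

Step 15
Reactants: 28 methyl 15-hydroxy-7-oxolabda-8(17),13E-dien-19-oate
Product: 29 methyl 7β,15-dihydroxylabda-8(17),13E-dien-19-oate
Conditions: NaBH4, CeCl3·7H2O, MeOH, −40 °C
Reagents that add atoms: none
Why: Luche 1,2-reduction, in which axial hydride delivery from the α-face of the ring B chair should give the equatorial 7β-alcohol (7S) and leaves the ester untouched.

Step 16
Reactants: 29 methyl 7β,15-dihydroxylabda-8(17),13E-dien-19-oate; 30 acetic anhydride
Product: 31 methyl 7β,15-diacetoxylabda-8(17),13E-dien-19-oate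
Conditions: Ac2O, pyridine, DMAP (cat.), CH2Cl2, rt
Reagents that add atoms: acetic anhydride (30), CC(=O)OC(C)=O
Why: exhaustive acetylation of both alcohols under nucleophilic catalysis by DMAP.

Step 17
Reactants: 31 methyl 7β,15-diacetoxylabda-8(17),13E-dien-19-oate
Product: 32 methyl (4S,5R,7S,9R,10R)-7-acetoxy-15-hydroxylabda-8(17),13E-dien-19-oate (CNP0329157.1)
Conditions: K2CO3 (0.2 equiv), MeOH, 0 °C
Reagents that add atoms: none
Why: base-catalysed transesterification should remove the unhindered primary allylic acetate much faster than the secondary C7 acetate, which is flanked by the exocyclic methylene and the ring.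

Compound list
1 | dimethyl (S)-malate | COC(=O)C[C@H](O)C(=O)OC | starting material
2 | allyl bromide | C=CCBr | starting material
3 | dimethyl (2S,3R)-2-hydroxy-3-(prop-2-en-1-yl)butanedioate | COC(=O)[C@H](CC=C)[C@H](O)C(=O)OC | intermediate
4 | iodomethane | CI | starting material
5 | dimethyl (2S,3S)-2-hydroxy-3-methyl-3-(prop-2-en-1-yl)butanedioate | COC(=O)[C@@](C)(CC=C)[C@H](O)C(=O)OC | intermediate
6 | methyl acetoacetate | CC(=O)CC(=O)OC | starting material
7 | trifluoromethanesulfonic anhydride | O=S(=O)(OS(=O)(=O)C(F)(F)F)C(F)(F)F | starting material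
8 | methyl (2E)-3-(trifluoromethanesulfonyloxy)but-2-enoate | COC(=O)/C=C(\C)OS(=O)(=O)C(F)(F)F | intermediate
9 | dimethyl (2S,3S)-3-[3-(9-borabicyclo[3.3.1]nonan-9-yl)propyl]-2-hydroxy-3-methylbutanedioate | COC(=O)[C@@](C)(CCCB1C2CCCC1CCC2)[C@H](O)C(=O)OC | intermediate
10 | dimethyl (2S,3S)-2-hydroxy-3-[(4E)-6-methoxy-4-methyl-6-oxohex-4-en-1-yl]-3-methylbutanedioate | COC(=O)/C=C(\C)CCC[C@](C)(C(=O)OC)[C@H](O)C(=O)OC | intermediate
11 | (2S,3S,7E)-2-hydroxy-9-methoxy-3-(methoxycarbonyl)-3,7-dimethyl-9-oxonon-7-enoic acid | COC(=O)/C=C(\C)CCC[C@](C)(C(=O)OC)[C@H](O)C(=O)O | intermediate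
12 | dimethyl (2E,7S)-7-formyl-3,7-dimethyloct-2-enedioate | COC(=O)/C=C(\C)CCC[C@](C)(C(=O)OC)C=O | intermediate
13 | 1-(triphenylphosphoranylidene)propan-2-one | CC(=O)C=P(c1ccccc1)(c1ccccc1)c1ccccc1 | starting material
14 | dimethyl (2E,7S)-3,7-dimethyl-7-[(1E)-3-oxobut-1-en-1-yl]oct-2-enedioate | COC(=O)/C=C(\C)CCC[C@](C)(C(=O)OC)/C=C/C(C)=O | intermediate
15 | tert-butyldimethylsilyl trifluoromethanesulfonate | CC(C)(C)[Si](C)(C)OS(=O)(=O)C(F)(F)F | starting material
16 | dimethyl (2E,7S)-7-[(1E)-3-(tert-butyldimethylsilyloxy)buta-1,3-dien-1-yl]-3,7-dimethyloct-2-enedioate | COC(=O)/C=C(\C)CCC[C@](C)(C(=O)OC)/C=C/C(=C)O[Si](C)(C)C(C)(C)C | intermediate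
17 | dimethyl (1S,4aS,5S,8aR)-7-(tert-butyldimethylsilyloxy)-1,4a-dimethyl-1,2,3,4,4a,5,6,8a-octahydronaphthalene-1,5-dicarboxylate (trans-fused; 4β-CO2Me, 5α-H, 9β-CO2Me, 10β-CH3, C6=C7 silyl enol ether) | C1C(O[Si](C)(C)C(C)(C)C)=C[C@@H]2[C@](C)(CCC[C@]2(C)C(=O)OC)[C@H]1C(=O)OC | intermediate
18 | methyltriphenylphosphonium bromide | C[P+](c1ccccc1)(c1ccccc1)c1ccccc1.[Br-] | starting material
19 | methyl (1S,4aS,5S,8aR)-7-(tert-butyldimethylsilyloxy)-5-formyl-1,4a-dimethyl-1,2,3,4,4a,5,6,8a-octahydronaphthalene-1-carboxylate | C1C(O[Si](C)(C)C(C)(C)C)=C[C@@H]2[C@](C)(CCC[C@]2(C)C(=O)OC)[C@H]1C=O | intermediate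
20 | methyl (1S,4aR,5R,8aR)-7-(tert-butyldimethylsilyloxy)-5-ethenyl-1,4a-dimethyl-1,2,3,4,4a,5,6,8a-octahydronaphthalene-1-carboxylate | C1C(O[Si](C)(C)C(C)(C)C)=C[C@@H]2[C@](C)(CCC[C@]2(C)C(=O)OC)[C@H]1C=C | intermediate
21 | (2E)-4-hydroxybut-2-en-2-yl trifluoromethanesulfonate | OC/C=C(\C)OS(=O)(=O)C(F)(F)F | intermediate
22 | methyl (1S,4aR,5S,8aR)-5-[2-(9-borabicyclo[3.3.1]nonan-9-yl)ethyl]-7-(tert-butyldimethylsilyloxy)-1,4a-dimethyl-1,2,3,4,4a,5,6,8a-octahydronaphthalene-1-carboxylate | C1C(O[Si](C)(C)C(C)(C)C)=C[C@@H]2[C@](C)(CCC[C@]2(C)C(=O)OC)[C@H]1CCB3C4CCCC3CCC4 | intermediate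
23 | methyl 7-(tert-butyldimethylsilyloxy)-15-hydroxy-17-norlabda-6,13E-dien-19-oate | C1C(O[Si](C)(C)C(C)(C)C)=C[C@@H]2[C@](C)(CCC[C@]2(C)C(=O)OC)[C@H]1CC/C(C)=C/CO | intermediate
24 | methyl 15-hydroxy-7-oxo-17-norlabd-13E-en-19-oate | C1C(=O)C[C@@H]2[C@](C)(CCC[C@]2(C)C(=O)OC)[C@H]1CC/C(C)=C/CO | intermediate
25 | N,N-dimethylmethyleneiminium iodide (Eschenmoser's salt) | C=[N+](C)C.[I-] | starting material
26 | methyl 17-(dimethylamino)-15-hydroxy-7-oxolabd-13E-en-19-oate (8β-H) | CN(C)C[C@@H]1C(=O)C[C@@H]2[C@](C)(CCC[C@]2(C)C(=O)OC)[C@H]1CC/C(C)=C/CO | intermediate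
27 | methyl 15-hydroxy-7-oxo-17-(trimethylammonio)labd-13E-en-19-oate iodide (8β-H) | C[N+](C)(C)C[C@@H]1C(=O)C[C@@H]2[C@](C)(CCC[C@]2(C)C(=O)OC)[C@H]1CC/C(C)=C/CO.[I-] | intermediate
28 | methyl 15-hydroxy-7-oxolabda-8(17),13E-dien-19-oate | C=C1C(=O)C[C@@H]2[C@](C)(CCC[C@]2(C)C(=O)OC)[C@H]1CC/C(C)=C/CO | intermediate
29 | methyl 7β,15-dihydroxylabda-8(17),13E-dien-19-oate | C=C1[C@@H](O)C[C@@H]2[C@](C)(CCC[C@]2(C)C(=O)OC)[C@H]1CC/C(C)=C/CO | intermediate
30 | acetic anhydride | CC(=O)OC(C)=O | starting material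
31 | methyl 7β,15-diacetoxylabda-8(17),13E-dien-19-oate | C=C1[C@@H](OC(C)=O)C[C@@H]2[C@](C)(CCC[C@]2(C)C(=O)OC)[C@H]1CC/C(C)=C/COC(C)=O | intermediate
32 | methyl (4S,5R,7S,9R,10R)-7-acetoxy-15-hydroxylabda-8(17),13E-dien-19-oate (CNP0329157.1) | C=C1[C@@H](OC(C)=O)C[C@@H]2[C@](C)(CCC[C@]2(C)C(=O)OC)[C@H]1CC/C(C)=C/CO | target

Total step count: 17. Longest linear sequence: 15 steps (steps 1, 2, 4–10 and 12–17); steps 3 and 11 are side branches.

Steps most likely to fail

Step 9. The cycloaddition may show poor endo/exo (ring-fusion) or diene-face selectivity, or may be so slow at the ester oxidation level that the silyl dienol ether erodes. The fallback sets out from 16 and returns at 19. DIBAL-H (2.2 equiv, CH2Cl2, −78 °C) should reduce only the conjugated ester of 16 and give methyl (2S,6E)-2-[(1E)-3-(tert-butyldimethylsilyloxy)buta-1,3-dien-1-yl]-8-hydroxy-2,6-dimethyloct-6-enoate F1. MnO2 (CH2Cl2, rt) then gives methyl (2S,6E)-2-[(1E)-3-(tert-butyldimethylsilyloxy)buta-1,3-dien-1-yl]-2,6-dimethyl-8-oxooct-6-enoate F2. This aldehyde-activated triene should cyclise in toluene at about 80 °C with the formyl group endo, a more reactive and more strongly endo-directing dienophile, to give aldehyde 19. Here 19 is isolated and methylenated with Ph3P=CH2 to 20 as in the second half of step 10.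

Step 14. Enolisation may occur on the wrong side of the ketone (C6), or methylenation may occur twice. The fallback sets out from 24 and returns at 28. Claisen formylation (NaH, HCO2Et, THF, 0 °C → rt) under thermodynamic control places the formyl group at C8, the position that corresponds to C2 of a trans-fused 3-ketone, and gives methyl 15-hydroxy-17-hydroxy-7-oxolabda-8(17),13E-dien-19-oate (the chelated 8-hydroxymethylene ketone) F3. Any C15 formate formed in passing is cleaved in the next operation. Treatment with aqueous formaldehyde and K2CO3 in THF (aldol addition, then retro-Claisen loss of formate) should give enone 28.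

Step 17. Over-methanolysis may remove the C7 acetate together with the C15 acetate. The fallback sets out from 29 and returns at 32. Selective silylation of the primary alcohol (TBDPSCl, imidazole, CH2Cl2, 0 °C) gives methyl 15-(tert-butyldiphenylsilyloxy)-7β-hydroxylabda-8(17),13E-dien-19-oate F4. Acetylation (Ac2O, pyridine, DMAP) gives methyl 7β-acetoxy-15-(tert-butyldiphenylsilyloxy)labda-8(17),13E-dien-19-oate F5. HF·pyridine in THF then removes the silyl group without touching the acetate and gives 32.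

Further compounds
F1 | step 9 | methyl (2S,6E)-2-[(1E)-3-(tert-butyldimethylsilyloxy)buta-1,3-dien-1-yl]-8-hydroxy-2,6-dimethyloct-6-enoate | OC/C=C(\C)CCC[C@](C)(C(=O)OC)/C=C/C(=C)O[Si](C)(C)C(C)(C)C
F2 | step 9 | methyl (2S,6E)-2-[(1E)-3-(tert-butyldimethylsilyloxy)buta-1,3-dien-1-yl]-2,6-dimethyl-8-oxooct-6-enoate | O=C/C=C(\C)CCC[C@](C)(C(=O)OC)/C=C/C(=C)O[Si](C)(C)C(C)(C)C
F3 | step 14 | methyl 15-hydroxy-17-hydroxy-7-oxolabda-8(17),13E-dien-19-oate (8-hydroxymethylene ketone) | O/C=C1\C(=O)C[C@@H]2[C@](C)(CCC[C@]2(C)C(=O)OC)[C@H]1CC/C(C)=C/CO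
F4 | step 17 | methyl 15-(tert-butyldiphenylsilyloxy)-7β-hydroxylabda-8(17),13E-dien-19-oate | C=C1[C@@H](O)C[C@@H]2[C@](C)(CCC[C@]2(C)C(=O)OC)[C@H]1CC/C(C)=C/CO[Si](c1ccccc1)(c1ccccc1)C(C)(C)C
F5 | step 17 | methyl 7β-acetoxy-15-(tert-butyldiphenylsilyloxy)labda-8(17),13E-dien-19-oate | C=C1[C@@H](OC(C)=O)C[C@@H]2[C@](C)(CCC[C@]2(C)C(=O)OC)[C@H]1CC/C(C)=C/CO[Si](c1ccccc1)(c1ccccc1)C(C)(C)C
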